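**Plan**

- Retrosynthesis (hydroazulene numbering of the target): first cut the two ester C–O bonds (angelate at C1, trimethoxybenzoate at C4). Then cut, in one operation, the C8a–CH3 bond and the C3–C3a bond of the cyclopentane. The remaining cycloheptadienone is cut at C6=C7 (metathesis), C8–C8a (allyl coupling), C4–C5 (allylmetal addition) and C2–C3 (aldol).
- Enabling feature: the tertiary carbinol C3 lies β to the C4 oxygen across ring-fusion carbon C3a (an aldol retron inside the five-membered ring), and the quaternary C8a is the β-carbon of that same C4 carbonyl. A C3a=C8a enone carrying the C1–C3 keto chain on C8a can therefore accept methyl and close C3–C3a in one event.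
- Forward order: acyclic C1–C3/isopropyl chain by aldol; alkyne to Z-iodoalkene to allyl coupling; ring-closing metathesis gives the seven-membered ring first; double oxidation; the cyclopentane is closed last; reduction and two esterifications finish.
- Stereochemistry: C1 from catalyst-controlled transfer hydrogenation; C8a from C1 in the methyl addition; C3a and C3 from the cis, chelated aldol closure; C4 from hydroxyl-directed reduction; angelate geometry from angelic acid.

Key step: step 10

Remark: the two carbinol carbons that become the C3 and C4 ketones in step 9 need no defined configuration and are carried as epimer mixtures from steps 1 and 5.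

**Route**

Step 1
Reactants: 1 4-(trimethylsilyl)but-3-yn-2-one; 2 2-methylpropanal
Product: 4 rac-5-hydroxy-6-methyl-1-(trimethylsilyl)hept-1-yn-3-one, via lithium enolate 3 (not isolated)
Conditions: lithium diisopropylamide (1.05 equiv), THF, −78 °C; then 2, −78 °C
Reagents that add atoms: none
Why: The kinetic lithium enolate of the methyl ynone adds to the aldehyde (directed aldol addition) and joins C2 to C3 with the isopropyl group in place; the new carbinol is left racemic because it is oxidised in step 9.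

Step 2
Reactants: 4 rac-5-hydroxy-6-methyl-1-(trimethylsilyl)hept-1-yn-3-one
Product: 5 (3S)-6-methyl-1-(trimethylsilyl)hept-1-yne-3,5-diol (both C5 epimers)
Conditions: Ru[(S,S)-TsDPEN](p-cymene) (2 mol %), i-PrOH, 25 °C
Reagents that add atoms: none
Why: Noyori asymmetric transfer hydrogenation of an alkynyl ketone, in which the (S,S)-TsDPEN ruthenium hydride distinguishes the alkynyl from the alkyl flank and sets the (S)-propargylic carbinol (future C1) by catalyst control.

Step 3
Reactants: 5 (3S)-6-methyl-1-(trimethylsilyl)hept-1-yne-3,5-diol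
Product: 6 (5S)-5-[(tert-butyldimethylsilyl)oxy]-2-methyl-7-(trimethylsilyl)hept-6-yn-3-ol (both C3 epimers)
Conditions: t-BuMe2SiCl (1.05 equiv), imidazole, CH2Cl2, −20 °C
Reagents that add atoms: tert-butyldimethylsilyl chloride, CC(C)(C)[Si](C)(C)Cl
Why: Site-selective silylation, since the propargylic hydroxyl is much less hindered than the isopropyl-flanked one, so the hydroxyl that must become the C3 ketone stays free.

Step 4
Reactants: 6 (5S)-5-[(tert-butyldimethylsilyl)oxy]-2-methyl-7-(trimethylsilyl)hept-6-yn-3-ol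
Product: 8 (4S)-4-[(tert-butyldimethylsilyl)oxy]-6-hydroxy-7-methyloct-2-ynal (both C6 epimers), via dilithium alkoxide acetylide 7 (not isolated)
Conditions: MeLi·LiBr (2.2 equiv), THF, 0 °C; then DMF, −78 → 0 °C; pH 7 aqueous work-up
Reagents that add atoms: N,N-dimethylformamide, CN(C)C=O
Why: MeLi·LiBr cleaves the alkynyl C–Si bond and deprotonates the alcohol, and the lithium acetylide is formylated by DMF (acetylide formylation) to supply C4 as an aldehyde.

Step 5
Reactants: 8 (4S)-4-[(tert-butyldimethylsilyl)oxy]-6-hydroxy-7-methyloct-2-ynal; 9 (2-methylprop-2-en-1-yl)magnesium chloride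
Product: 10 (7S)-7-[(tert-butyldimethylsilyl)oxy]-2,10-dimethylundec-1-en-5-yne-4,9-diol (epimers at C4 and C9)
Conditions: 9 (2.2 equiv), THF, −78 °C
Reagents that add atoms: none
Why: 1,2-Addition of the allylic Grignard reagent to the ynal brings in C5, C6 and the C6 methyl group; the new carbinol (future C4) forms as both epimers, which is harmless because it is oxidised in step 9.

Step 6
Reactants: 10 (7S)-7-[(tert-butyldimethylsilyl)oxy]-2,10-dimethylundec-1-en-5-yne-4,9-diol
Product: 12 (5Z,7S)-7-[(tert-butyldimethylsilyl)oxy]-6-iodo-2,10-dimethylundeca-1,5-diene-4,9-diol, via cyclic sodium alkenylalanate 11 (not isolated)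
Conditions: NaAlH2(OCH2CH2OMe)2 (Red-Al, 4 equiv), THF, 0 → 25 °C; then I2, −78 °C
Reagents that add atoms: iodine, II
Why: Hydroxyl-directed trans-hydroalumination of the propargylic alcohol puts hydride on the proximal and aluminium on the distal alkyne carbon within a five-membered alanate, and iodinolysis with retention gives the Z-iodoalkene, fixing the cis relation of C4 and the future C8 that the seven-membered ring needs.

Step 7
Reactants: 12 (5Z,7S)-7-[(tert-butyldimethylsilyl)oxy]-6-iodo-2,10-dimethylundeca-1,5-diene-4,9-diol; 13 tributyl(prop-2-en-1-yl)stannane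
Product: 14 (5E,7S)-7-[(tert-butyldimethylsilyl)oxy]-2,10-dimethyl-6-(prop-2-en-1-yl)undeca-1,5-diene-4,9-diol
Conditions: Pd2(dba)3 (5 mol %), AsPh3, CuI (cat.), DMF, 45 °C
Reagents that add atoms: none
Why: Stille coupling of the alkenyl iodide with the allylstannane proceeds with retention of alkene geometry and installs C8 and C7 as a skipped diene.

Step 8
Reactants: 14 (5E,7S)-7-[(tert-butyldimethylsilyl)oxy]-2,10-dimethyl-6-(prop-2-en-1-yl)undeca-1,5-diene-4,9-diol
Product: 15 3-[(1S)-1-[(tert-butyldimethylsilyl)oxy]-3-hydroxy-4-methylpentyl]-6-methylcyclohepta-2,5-dien-1-ol (epimers at ring C1 and side-chain C3)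
Conditions: second-generation Grubbs catalyst RuCl2(=CHPh)(H2IMes)(PCy3) (5 mol %), CH2Cl2 (2 mM), 40 °C
Reagents that add atoms: none
Why: Ring-closing metathesis of the allyl and 2-methylallyl groups, held on the same side by the trisubstituted alkene, closes the seven-membered ring and creates the trisubstituted C6=C7 alkene with loss of ethene.

Step 9
Reactants: 15 3-[(1S)-1-[(tert-butyldimethylsilyl)oxy]-3-hydroxy-4-methylpentyl]-6-methylcyclohepta-2,5-dien-1-ol
Product: 16 3-[(1S)-1-[(tert-butyldimethylsilyl)oxy]-4-methyl-3-oxopentyl]-6-methylcyclohepta-2,5-dien-1-one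
Conditions: Dess–Martin periodinane (3 equiv), NaHCO3, CH2Cl2, 0 → 25 °C
Reagents that add atoms: none
Why: Dess–Martin oxidation turns both secondary alcohols into ketones under buffered, non-enolising conditions, which removes the two stereorandom centres and should keep the skipped dienone out of conjugation.

Step 10
Reactants: 16 3-[(1S)-1-[(tert-butyldimethylsilyl)oxy]-4-methyl-3-oxopentyl]-6-methylcyclohepta-2,5-dien-1-one
Product: 18 (1S,3S,3aS,8aR)-1-[(tert-butyldimethylsilyl)oxy]-3-hydroxy-6,8a-dimethyl-3-(propan-2-yl)-2,3,3a,5,8,8a-hexahydroazulen-4(1H)-one, via lithium enolate 17 (not isolated)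
Conditions: Me2CuLi (from CuI and MeLi, 2.5 equiv), Et2O, −78 → −20 °C; aqueous work-up
Reagents that add atoms: lithium dimethylcuprate, [Li+].C[Cu-]C
Why: The cuprate forms a π-complex with the enone and transfers methyl to its β-carbon (C8a, target numbering), which creates the quaternary centre and a regiodefined C3a=C4 lithium enolate that deprotonation could not give selectively, and this enolate adds to the tethered isopropyl ketone to close the cyclopentane. The closest known reaction type is the tandem organocopper conjugate addition–intramolecular aldol cyclisation of keto-enones. The ring closes in the 5-(enolexo)-exo-trig mode. C8a is controlled by the silyloxy stereocentre C1 in a Felkin–Anh-type arrangement (C–OSi anti to the incoming methyl, the CH2 chain inside next to the flat C3a, H outside next to the ring CH2); C3a must be cis to the three-atom tether, which gives the cis ring fusion; C3 follows from the lithium-chelated closed transition state that places the hydroxyl syn to the C4 carbonyl and the isopropyl group on the convex face. The step needs 1,4-addition in preference to attack on the saturated ketone, which the soft cuprate at low temperature and the single conjugated β-carbon (C6=C7 is not conjugated) should secure, and π-facial selectivity at C8a, which rests on C1.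

Step 11
Reactants: 18 (1S,3S,3aS,8aR)-1-[(tert-butyldimethylsilyl)oxy]-3-hydroxy-6,8a-dimethyl-3-(propan-2-yl)-2,3,3a,5,8,8a-hexahydroazulen-4(1H)-one
Product: 19 (1S,3S,3aR,4R,8aR)-1-[(tert-butyldimethylsilyl)oxy]-6,8a-dimethyl-3-(propan-2-yl)-1,2,3,3a,4,5,8,8a-octahydroazulene-3,4-diol
Conditions: Me4NBH(OAc)3, MeCN/AcOH (1:1), −30 °C
Reagents that add atoms: none
Why: Evans–Saksena reduction, in which the tertiary C3 hydroxyl binds boron and delivers hydride intramolecularly to the face of the C4 ketone on which it lies, giving the 1,3-anti diol and so the (4R) carbinol.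

Step 12
Reactants: 19 (1S,3S,3aR,4R,8aR)-1-[(tert-butyldimethylsilyl)oxy]-6,8a-dimethyl-3-(propan-2-yl)-1,2,3,3a,4,5,8,8a-octahydroazulene-3,4-diol; 20 3,4,5-trimethoxybenzoyl chloride
Product: 21 (1S,3S,3aR,4R,8aR)-1-[(tert-butyldimethylsilyl)oxy]-3-hydroxy-6,8a-dimethyl-3-(propan-2-yl)-1,2,3,3a,4,5,8,8a-octahydroazulen-4-yl 3,4,5-trimethoxybenzoate
Conditions: Et3N, DMAP (cat.), CH2Cl2, 0 → 40 °C
Reagents that add atoms: none
Why: DMAP-catalysed acylation with the aroyl chloride occurs only at the secondary C4 hydroxyl, the tertiary C3 hydroxyl being unreactive.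

Step 13
Reactants: 21 (1S,3S,3aR,4R,8aR)-1-[(tert-butyldimethylsilyl)oxy]-3-hydroxy-6,8a-dimethyl-3-(propan-2-yl)-1,2,3,3a,4,5,8,8a-octahydroazulen-4-yl 3,4,5-trimethoxybenzoate
Product: 22 (1S,3S,3aR,4R,8aR)-1,3-dihydroxy-6,8a-dimethyl-3-(propan-2-yl)-1,2,3,3a,4,5,8,8a-octahydroazulen-4-yl 3,4,5-trimethoxybenzoate
Conditions: HF·pyridine, THF/pyridine, 0 → 25 °C
Reagents that add atoms: none
Why: Fluoride-mediated silyl ether cleavage frees the C1 hydroxyl under mildly acidic conditions that should leave the aryl ester, the tertiary alcohol and the alkene untouched.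

Step 14
Reactants: 22 (1S,3S,3aR,4R,8aR)-1,3-dihydroxy-6,8a-dimethyl-3-(propan-2-yl)-1,2,3,3a,4,5,8,8a-octahydroazulen-4-yl 3,4,5-trimethoxybenzoate; 23 angelic acid [(2Z)-2-methylbut-2-enoic acid]
Product: 25 (1S,3S,3aR,4R,8aR)-3-hydroxy-6,8a-dimethyl-3-(propan-2-yl)-4-[(3,4,5-trimethoxybenzoyl)oxy]-1,2,3,3a,4,5,8,8a-octahydroazulen-1-yl (2Z)-2-methylbut-2-enoate, via angelic 2,4,6-trichlorobenzoic anhydride 24 (not isolated)
Conditions: 23, 2,4,6-trichlorobenzoyl chloride, Et3N, toluene, 25 °C; then 22, 80 °C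
Reagents that add atoms: none
Why: Yamaguchi-type esterification through the mixed anhydride acylates the hindered secondary C1 hydroxyl without a nucleophilic catalyst, conditions under which the Z-alkene of the angelate should not isomerise to the tiglate, while the tertiary hydroxyl does not react.

**Compound list**

1 | 4-(trimethylsilyl)but-3-yn-2-one | CC(=O)C#C[Si](C)(C)C | starting material
2 | 2-methylpropanal | CC(C)C=O | starting material
3 | lithium enolate of 1 | [Li+].C=C([O-])C#C[Si](C)(C)C | intermediate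
4 | rac-5-hydroxy-6-methyl-1-(trimethylsilyl)hept-1-yn-3-one | CC(C)C(O)CC(=O)C#C[Si](C)(C)C | intermediate
5 | (3S)-6-methyl-1-(trimethylsilyl)hept-1-yne-3,5-diol, both C5 epimers | CC(C)C(O)C[C@H](O)C#C[Si](C)(C)C | intermediate
6 | (5S)-5-[(tert-butyldimethylsilyl)oxy]-2-methyl-7-(trimethylsilyl)hept-6-yn-3-ol, both C3 epimers | CC(C)C(O)C[C@H](O[Si](C)(C)C(C)(C)C)C#C[Si](C)(C)C | intermediate
7 | dilithium alkoxide acetylide from 6 | [Li+].[Li+].CC(C)C([O-])C[C@H](O[Si](C)(C)C(C)(C)C)C#[C-] | intermediate
8 | (4S)-4-[(tert-butyldimethylsilyl)oxy]-6-hydroxy-7-methyloct-2-ynal, both C6 epimers | CC(C)C(O)C[C@H](O[Si](C)(C)C(C)(C)C)C#CC=O | intermediate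
9 | (2-methylprop-2-en-1-yl)magnesium chloride | CC(=C)C[Mg]Cl | starting material
10 | (7S)-7-[(tert-butyldimethylsilyl)oxy]-2,10-dimethylundec-1-en-5-yne-4,9-diol, epimers at C4 and C9 | CC(C)C(O)C[C@H](O[Si](C)(C)C(C)(C)C)C#CC(O)CC(C)=C | intermediate
11 | cyclic sodium alkenylalanate (five-membered O–Al–C ring; the remote alkoxide is drawn as the free alcohol) | [Na+].CC(C)C(O)C[C@H](O[Si](C)(C)C(C)(C)C)C1=CC(CC(C)=C)O[Al-]1(OCCOC)OCCOC | intermediate
12 | (5Z,7S)-7-[(tert-butyldimethylsilyl)oxy]-6-iodo-2,10-dimethylundeca-1,5-diene-4,9-diol | CC(C)C(O)C[C@H](O[Si](C)(C)C(C)(C)C)/C(I)=C/C(O)CC(C)=C | intermediate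
13 | tributyl(prop-2-en-1-yl)stannane | C=CC[Sn](CCCC)(CCCC)CCCC | starting material
14 | (5E,7S)-7-[(tert-butyldimethylsilyl)oxy]-2,10-dimethyl-6-(prop-2-en-1-yl)undeca-1,5-diene-4,9-diol | CC(C)C(O)C[C@H](O[Si](C)(C)C(C)(C)C)/C(CC=C)=C/C(O)CC(C)=C | intermediate
15 | 3-[(1S)-1-[(tert-butyldimethylsilyl)oxy]-3-hydroxy-4-methylpentyl]-6-methylcyclohepta-2,5-dien-1-ol | CC(C)C(O)C[C@H](O[Si](C)(C)C(C)(C)C)C1=CC(O)CC(C)=CC1 | intermediate
16 | 3-[(1S)-1-[(tert-butyldimethylsilyl)oxy]-4-methyl-3-oxopentyl]-6-methylcyclohepta-2,5-dien-1-one | CC(C)C(=O)C[C@H](O[Si](C)(C)C(C)(C)C)C1=CC(=O)CC(C)=CC1 | intermediate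
17 | lithium enolate after methyl transfer (quaternary carbon R) | [Li+].CC(C)C(=O)C[C@H](O[Si](C)(C)C(C)(C)C)[C@]1(C)CC=C(C)CC([O-])=C1 | intermediate
18 | (1S,3S,3aS,8aR)-1-[(tert-butyldimethylsilyl)oxy]-3-hydroxy-6,8a-dimethyl-3-(propan-2-yl)-2,3,3a,5,8,8a-hexahydroazulen-4(1H)-one | CC(C)(C)[Si](C)(C)O[C@H]1C[C@](O)(C(C)C)[C@H]2C(=O)CC(C)=CC[C@@]12C | intermediate
19 | (1S,3S,3aR,4R,8aR)-1-[(tert-butyldimethylsilyl)oxy]-6,8a-dimethyl-3-(propan-2-yl)-1,2,3,3a,4,5,8,8a-octahydroazulene-3,4-diol | CC(C)(C)[Si](C)(C)O[C@H]1C[C@](O)(C(C)C)[C@H]2[C@H](O)CC(C)=CC[C@@]12C | intermediate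
20 | 3,4,5-trimethoxybenzoyl chloride | COc1cc(cc(OC)c1OC)C(Cl)=O | starting material
21 | (1S,3S,3aR,4R,8aR)-1-[(tert-butyldimethylsilyl)oxy]-3-hydroxy-6,8a-dimethyl-3-(propan-2-yl)-1,2,3,3a,4,5,8,8a-octahydroazulen-4-yl 3,4,5-trimethoxybenzoate | CC(C)(C)[Si](C)(C)O[C@H]1C[C@](O)(C(C)C)[C@H]2[C@H](OC(=O)c3cc(OC)c(OC)c(OC)c3)CC(C)=CC[C@@]12C | intermediate
22 | (1S,3S,3aR,4R,8aR)-1,3-dihydroxy-6,8a-dimethyl-3-(propan-2-yl)-1,2,3,3a,4,5,8,8a-octahydroazulen-4-yl 3,4,5-trimethoxybenzoate | O[C@H]1C[C@](O)(C(C)C)[C@H]2[C@H](OC(=O)c3cc(OC)c(OC)c(OC)c3)CC(C)=CC[C@@]12C | intermediate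
23 | angelic acid, (2Z)-2-methylbut-2-enoic acid | C/C=C(/C)C(O)=O | starting material
24 | angelic 2,4,6-trichlorobenzoic anhydride | C/C=C(/C)C(=O)OC(=O)c1c(Cl)cc(Cl)cc1Cl | intermediate
25 | (1S,3S,3aR,4R,8aR)-3-hydroxy-6,8a-dimethyl-3-(propan-2-yl)-4-[(3,4,5-trimethoxybenzoyl)oxy]-1,2,3,3a,4,5,8,8a-octahydroazulen-1-yl (2Z)-2-methylbut-2-enoate | C/C=C(/C)C(=O)O[C@H]1C[C@](O)(C(C)C)[C@H]2[C@H](OC(=O)c3cc(OC)c(OC)c(OC)c3)CC(C)=CC[C@@]12C | target

**Step count and risks**

Total steps: 14. Longest linear sequence: 14 steps (from 1).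

Steps most likely to fail:

1. Step 10. The methyl group may add with poor π-facial selectivity at C8a, or the addition to the β,β-disubstituted enone may be slow enough for the cuprate to attack the side-chain ketone. The fallback sets out from 16 and returns to the route at 18. A copper-catalysed enantioselective conjugate addition of AlMe3 (copper thiophene-2-carboxylate, a chiral phosphoramidite ligand of the series matched to the substrate, Et2O, −30 °C) puts C8a under catalyst control. The aluminium enolate is trapped with Me3SiOTf to give the isolable trimethylsilyl enol ether F1, whose diastereomers can be separated. TiCl4 (CH2Cl2, −78 °C) then closes the cyclopentane by an intramolecular Mukaiyama aldol addition to give 18.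

2. Step 6. The alkenylalanate may lose the neighbouring silyloxy group by β-elimination to an allene, or the hydrometalation may not be fully regioselective. The fallback sets out from 10 and returns at 12. Ruthenium-catalysed trans-hydrosilylation ([Cp*Ru(MeCN)3]PF6, Et3SiH, CH2Cl2, 0 °C) runs under neutral conditions and places silicon on the alkyne carbon distal to the free propargylic hydroxyl, giving the Z-alkenylsilane F2. Iododesilylation with N-iodosuccinimide in 1,1,1,3,3,3-hexafluoropropan-2-ol exchanges silicon for iodine with retention and gives 12.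

3. Step 14. Acylation of the neopentyl-type C1 hydroxyl may be slow, so that prolonged heating isomerises the angelate to the tiglate. The fallback sets out from 22 and returns at 25. Esterification of 22 with 2-[bis(2,2,2-trifluoroethoxy)phosphoryl]propanoic acid (N,N'-dicyclohexylcarbodiimide, DMAP, CH2Cl2) gives the phosphonate ester F3. A Still–Gennari olefination with acetaldehyde (KN(SiMe3)2, 18-crown-6, THF, −78 °C) then builds the Z-configured 2-methylbut-2-enoate on the molecule and gives 25 directly.

**Further compounds**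

F1 | step 10 | (5S)-5-[(tert-butyldimethylsilyl)oxy]-5-[(1R)-1,4-dimethyl-6-[(trimethylsilyl)oxy]cyclohepta-3,6-dien-1-yl]-2-methylpentan-3-one | CC(C)C(=O)C[C@H](O[Si](C)(C)C(C)(C)C)[C@]1(C)CC=C(C)CC(O[Si](C)(C)C)=C1
F2 | step 6 | (5Z,7S)-7-[(tert-butyldimethylsilyl)oxy]-2,10-dimethyl-6-(triethylsilyl)undeca-1,5-diene-4,9-diol | CC(C)C(O)C[C@H](O[Si](C)(C)C(C)(C)C)/C(=C/C(O)CC(C)=C)[Si](CC)(CC)CC
F3 | step 14 | (1S,3S,3aR,4R,8aR)-1-({2-[bis(2,2,2-trifluoroethoxy)phosphoryl]propanoyl}oxy)-3-hydroxy-6,8a-dimethyl-3-(propan-2-yl)-1,2,3,3a,4,5,8,8a-octahydroazulen-4-yl 3,4,5-trimethoxybenzoate | CC(C(=O)O[C@H]1C[C@](O)(C(C)C)[C@H]2[C@H](OC(=O)c3cc(OC)c(OC)c(OC)c3)CC(C)=CC[C@@]12C)P(=O)(OCC(F)(F)F)OCC(F)(F)F
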